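The six-membered ring C1–C2–C3–C4–C4a–C8a is built one carbon short and then enlarged. (R)-Carvone supplies ring 2, C8a and, through its isopropenyl group, C1, the C1 methyl and C2; an acetate arm brings C3 and C4. Titanium-mediated ester–alkene coupling welds these into a cyclopropanol fused to the five-membered ring C1–C3–C4–C4a–C8a. The key step exploits the 1,3-relationship of the C3 oxygen and the methyl-bearing C1: FeCl3 cleaves the internal C1–C3 cyclopropane bond, C2 enters the ring, and loss of HCl gives the cyclohexenone, whose C1 and C4 are then functionalised under stereocontrol by the trans ring fusion.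

Key step: step 6

Locants used below (decalin core): ring 1 = C1 (tertiary carbinol), C2, C3 (acyloxy carbon), C4 (carbon bearing the acrylic acid), C4a, C8a; ring 2 = C4a, C5, C6 (methyl), C7 (acetoxy carbon), C8, C8a.

Step 1
Reactants: 1 (R)-(−)-carvone; 2 ethyl bromoacetate
Product: 3 ethyl 2-[(1S,6R)-3-methyl-2-oxo-6-(prop-1-en-2-yl)cyclohex-3-en-1-yl]acetate
Conditions: LiN(iPr)2, THF, −78 °C; then 2, −78 to −30 °C
Reagents that add atoms: none
Why: Kinetic enolate alkylation: LiN(iPr)2 removes a proton from the CH2 flanking the carbonyl (future C4a) and the bromide is displaced on the face anti to the neighbouring isopropenyl group, which should set C4a trans to C8a.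

Step 2
Reactants: 3 keto ester
Product: 4 epoxy ketone (C6–C7 oxirane trans to the isopropenyl group)
Conditions: 30% H2O2, NaOH (0.3 equiv), EtOH, 0 °C
Reagents that add atoms: hydrogen peroxide, OO
Why: Weitz–Scheffer nucleophilic epoxidation touches only the enone; the hydroperoxide anion should add axially to C7 anti to the C8a substituent, as with carvone itself, placing the oxirane trans to the isopropenyl group.

Step 3
Reactants: 4 epoxy ketone
Product: 6 allylic alcohol (C5=C6, C7–OH trans to isopropenyl), via epoxy hydrazone 5 (not isolated)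
Conditions: N2H4·H2O, AcOH (cat.), EtOH, 0 °C to rt
Reagents that add atoms: none
Why: Wharton transposition: the epoxy hydrazone fragments with loss of N2 to the C5=C6 alkene and the C7 alcohol, whose configuration is that of the oxirane C7–O bond, while the short, cold exposure should spare the ethyl ester.

Step 4
Reactants: 6 allylic alcohol
Product: 7 triisopropylsilyl ether of 6
Conditions: iPr3SiOTf, 2,6-lutidine, CH2Cl2, −78 to 0 °C
Reagents that add atoms: triisopropylsilyl trifluoromethanesulfonate, CC(C)[Si](C(C)C)(C(C)C)OS(=O)(=O)C(F)(F)F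
Why: Silyl ether formation on the hindered axial allylic alcohol with the reactive triflate protects it against the Grignard reagent, the bases and the oxidants that follow.

Step 5
Reactants: 7 silyl ether
Product: 8 tricyclic cyclopropanol (bicyclo[3.1.0]hexan-1-ol: OH on C3, methyl on C1, cyclopropane CH2 = C2, trans-fused to ring 2)
Conditions: ClTi(OiPr)3 (1.2 equiv), c-C6H11MgCl (4.5 equiv, slow addition), THF, rt
Reagents that add atoms: none
Why: Intramolecular Kulinkovich cyclopropanation: the titanacyclopropane made from the Grignard reagent exchanges onto the isopropenyl alkene and inserts the tethered ester, closing the five-membered ring C1–C3–C4–C4a–C8a and then the cyclopropanol; either cyclopropane-face isomer serves because C1 and C3 lose their configuration in step 6.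

Step 6
Reactants: 8 cyclopropanol
Product: 10 enone (C3=O conjugated to C1=C2, methyl on C1), via β-chloro ketone 9 (not isolated)
Conditions: FeCl3 (2.2 equiv), DMF, 0 °C to rt; then NaOAc, MeOH, reflux
Reagents that add atoms: none
Why: FeCl3 oxidises the cyclopropanol O–H to an alkoxy radical, which undergoes β-scission of the internal C1–C3 bond to the 3-oxocyclohexyl radical at C1; chlorine transfer from a second FeCl3 gives β-chloro ketone 9, and acetate then removes HCl by an E1cB path to the conjugated enone. The closest known reaction type is the Saegusa–Ito one-carbon ring expansion of 1-siloxy- or 1-hydroxybicyclo[n.1.0]alkanes with FeCl3. No ring is closed in this step: the five-membered ring C1–C3–C4–C4a–C8a becomes the six-membered ring by insertion of the cyclopropane methylene C2 between C1 and C3, and ring 2 is untouched. No stereocentre is created, since C1 and C3 end trigonal, so both cyclopropane-face isomers of 8 converge while C4a and C8a keep the trans relation set in step 1. The step needs cleavage of the internal rather than the external cyclopropane bond; the methyl group makes the C1 radical tertiary, and any primary radical from external cleavage can re-close onto the carbonyl and re-open in the Dowd–Beckwith manner to the same six-membered radical. It also needs the trisubstituted C5=C6 alkene and the silyl ether to survive, which the mild one-electron oxidant in DMF should allow.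

Step 7
Reactants: 10 enone
Product: 11 epoxy ketone (C1–C2 oxirane anti to H-8a)
Conditions: 30% H2O2, NaOH, MeOH, 0 °C
Reagents that add atoms: hydrogen peroxide, OO
Why: Weitz–Scheffer epoxidation of the β-methyl enone; axial attack of the hydroperoxide at C1 on the face anti to H-8a, the course known for trans-fused octalenones, should place the C1–O bond axial and anti to H-8a with the methyl equatorial.

Step 8
Reactants: 11 epoxy ketone; 12 tert-butyl bromoacetate
Product: 13 C4-alkylated epoxy ketone (CH2CO2tBu on C4, cis to H-8a)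
Conditions: LiN(iPr)2, THF, −78 °C; then 12, DMPU, −78 to −40 °C
Reagents that add atoms: none
Why: Kinetic α′-enolate alkylation: C4 carries the only acidic CH2, and the bromoacetate should enter axially on the face anti to the oxirane and to H-4a, which sets C4 with the side chain cis to H-8a.

Step 9
Reactants: 13 alkylated epoxy ketone
Product: 14 β-hydroxy ketone (C1 tertiary alcohol, C3 ketone)
Conditions: SmI2 (2.5 equiv), THF/MeOH, −90 °C
Reagents that add atoms: none
Why: SmI2 reduction of an α,β-epoxy ketone cleaves only the Cα–O bond at C2, unveiling the β-hydroxy ketone with the tertiary C1 alcohol unchanged in configuration and without base that could epimerise C4.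

Step 10
Reactants: 14 β-hydroxy ketone
Product: 15 1,3-anti diol (C3–OH equatorial, cis to the C4 side chain)
Conditions: Me4NBH(OAc)3, AcOH/MeCN (1:1), −30 °C
Reagents that add atoms: none
Why: Evans–Saksena hydroxyl-directed reduction: the axial C1 alkoxyborohydride delivers hydride to the same face of the C3 ketone, which should give the 1,3-anti diol with the C3 hydroxyl equatorial and cis to the C4 side chain, while the tert-butyl ester resists lactonisation.

Step 11
Reactants: 15 diol ester
Product: 18 tert-butyl acrylate diol, via Mannich base 16 (not isolated), via ammonium iodide 17 (not isolated)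
Conditions: LiN(iPr)2 (3.5 equiv), THF, −78 °C; CH2=NMe2+ I−, −78 to 0 °C; then MeI, MeOH, rt; then aq. NaHCO3, EtOAc, rt
Reagents that add atoms: Eschenmoser's salt (N,N-dimethylmethyleneiminium iodide), C=[N+](C)C.[I-]
Why: Mannich aminomethylation of the ester enolate with Eschenmoser's salt followed by N-methylation and Hofmann-type β-elimination is the standard α-methylenation; excess base keeps both hydroxyls as alkoxides and the stereocentres are not involved.

Step 12
Reactants: 19 2-butyne-1,4-diol
Product: 20 (E)-2-(tributylstannyl)but-2-ene-1,4-diol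
Conditions: Bu3SnH, Pd(PPh3)4 (2 mol%), THF, 0 °C to rt
Reagents that add atoms: tributyltin hydride, CCCC[SnH](CCCC)CCCC
Why: Pd-catalysed hydrostannation adds H and Sn syn across the symmetrical alkyne, so the two hydroxymethyl groups end cis and no regiochemistry arises.

Step 13
Reactants: 20 stannyl diol
Product: 21 2,2-dimethyl-5-(tributylstannyl)-4,7-dihydro-1,3-dioxepine
Conditions: Me2C(OMe)2, PPTS (cat.), CH2Cl2, rt
Reagents that add atoms: 2,2-dimethoxypropane, COC(C)(C)OC
Why: Acid-catalysed transacetalisation closes the seven-membered acetonide, possible only because the CH2OH groups are cis, and PPTS is mild enough for the vinylstannane.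

Step 14
Reactants: 21 stannyl dioxepine
Product: 23 2,2-dimethyl-4,7-dihydro-1,3-dioxepine-5-carboxylic acid, via vinyllithium 22 (not isolated)
Conditions: MeLi, THF, −78 °C; then CO2 (g), −78 °C to rt; aq. NaH2PO4
Reagents that add atoms: carbon dioxide, O=C=O
Why: Tin–lithium exchange with retention gives the ring-locked vinyllithium, which cannot eliminate alkoxide to an allene within the seven-membered ring, and carboxylation then gives the acid.

Step 15
Reactants: 18 tert-butyl acrylate diol; 23 dioxepine carboxylic acid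
Product: 25 C3 ester (acetonide-protected side chain, C7–OSi(iPr)3, tert-butyl acrylate), via mixed anhydride 24 (not isolated)
Conditions: 23, 2,4,6-Cl3C6H2COCl, Et3N, toluene, rt; then 18, DMAP, toluene, rt
Reagents that add atoms: none
Why: Yamaguchi esterification through the mixed anhydride acylates the secondary C3 hydroxyl; the tertiary C1 alcohol should stay free.

Step 16
Reactants: 25 silyl-protected ester
Product: 26 C7 allylic alcohol (hydroxyl cis to H-8a)
Conditions: Bu4NF, AcOH, THF, 0 °C to rt
Reagents that add atoms: none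
Why: Fluoride cleavage of the silyl ether; acetic acid buffering protects the esters, and the acetonide and tert-butyl ester are inert to fluoride.

Step 17
Reactants: 26 C7 alcohol
Product: 27 C7 acetate (inverted, trans to H-8a)
Conditions: AcOH, PPh3, DIAD, THF, 0 °C to rt
Reagents that add atoms: acetic acid, CC(=O)O
Why: Mitsunobu esterification displaces the activated axial C7 oxygen with acetate by SN2 inversion, giving the equatorial acetate trans to H-8a required by the target, while the tertiary C1 alcohol cannot be activated.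

Step 18
Reactants: 27 protected acetate
Product: 28 CNP0468194.2 (target acid)
Conditions: TFA/CH2Cl2 (1:2), H2O (5 equiv), 0 °C to rt
Reagents that add atoms: none
Why: Acidolysis removes the tert-butyl ester as 2-methylpropene and hydrolyses the seven-membered acetonide in one operation, conditions under which the acetate, the enoate and the tertiary alcohol should persist at low temperature.

Compound list
1 | (R)-(−)-carvone, (5R)-2-methyl-5-(prop-1-en-2-yl)cyclohex-2-en-1-one | CC1=CC[C@H](CC1=O)C(C)=C | starting material
2 | ethyl bromoacetate | CCOC(=O)CBr | starting material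
3 | ethyl 2-[(1S,6R)-3-methyl-2-oxo-6-(prop-1-en-2-yl)cyclohex-3-en-1-yl]acetate (acetate arm trans to isopropenyl) | CCOC(=O)C[C@@H]1C(=O)C(C)=CC[C@H]1C(C)=C | intermediate
4 | epoxy ketone: 3 with the enone alkene (C6–C7) as oxirane, oxirane oxygen trans to isopropenyl | CCOC(=O)C[C@@H]1C(=O)[C@]2(C)O[C@@H]2C[C@H]1C(C)=C | intermediate
5 | hydrazone of 4 at the C5 carbonyl | CCOC(=O)C[C@@H]1C(=NN)[C@]2(C)O[C@@H]2C[C@H]1C(C)=C | intermediate
6 | ethyl 2-[4-hydroxy-3-methyl-6-(prop-1-en-2-yl)cyclohex-2-en-1-yl]acetate; hydroxyl and acetate arm both trans to isopropenyl | CCOC(=O)C[C@@H]1C=C(C)[C@H](O)C[C@H]1C(C)=C | intermediate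
7 | triisopropylsilyl ether of 6 | CCOC(=O)C[C@@H]1C=C(C)[C@H](O[Si](C(C)C)(C(C)C)C(C)C)C[C@H]1C(C)=C | intermediate
8 | tricyclic cyclopropanol: C3 carbinol and C1 (methyl) are the bridgeheads of a cyclopropane whose CH2 is C2; five-membered ring C1–C3–C4–C4a–C8a trans-fused to ring 2; drawn with the cyclopropane CH2 on the face of H-4a | O[C@]12C[C@@H]3C=C(C)[C@H](O[Si](C(C)C)(C(C)C)C(C)C)C[C@H]3[C@@]1(C)C2 | intermediate
9 | β-chloro ketone: decalin with C3 ketone, C1 bearing Cl and CH3 (both C1 epimers), C5=C6, 7-silyloxy | O=C1C[C@@H]2C=C(C)[C@H](O[Si](C(C)C)(C(C)C)C(C)C)C[C@H]2C(C)(Cl)C1 | intermediate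
10 | enone: trans-fused decalin, C3=O conjugated to C1=C2 (C1 methyl), C5=C6 (C6 methyl), 7-silyloxy | O=C1C[C@@H]2C=C(C)[C@H](O[Si](C(C)C)(C(C)C)C(C)C)C[C@H]2C(C)=C1 | intermediate
11 | epoxy ketone: 10 with C1–C2 oxirane on the face anti to H-8a | O=C1C[C@@H]2C=C(C)[C@H](O[Si](C(C)C)(C(C)C)C(C)C)C[C@H]2[C@@]3(C)O[C@H]31 | intermediate
12 | tert-butyl bromoacetate | CC(C)(C)OC(=O)CBr | starting material
13 | 11 carrying CH2CO2tBu on C4, axial, cis to H-8a | CC(C)(C)OC(=O)C[C@@H]1[C@@H]2C=C(C)[C@H](O[Si](C(C)C)(C(C)C)C(C)C)C[C@H]2[C@@]3(C)O[C@H]3C1=O | intermediate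
14 | β-hydroxy ketone: C1 (CH3)(OH) with OH anti to H-8a, C3 ketone, C4 side chain as in 13 | CC(C)(C)OC(=O)C[C@@H]1[C@@H]2C=C(C)[C@H](O[Si](C(C)C)(C(C)C)C(C)C)C[C@H]2[C@@](C)(O)CC1=O | intermediate
15 | diol: 14 reduced at C3, C3–OH anti to C1–OH and cis to the C4 side chain | CC(C)(C)OC(=O)C[C@@H]1[C@@H]2C=C(C)[C@H](O[Si](C(C)C)(C(C)C)C(C)C)C[C@H]2[C@@](C)(O)C[C@@H]1O | intermediate
16 | Mannich base: 15 with CH2NMe2 on the ester α-carbon (both epimers there) | CN(C)CC(C(=O)OC(C)(C)C)[C@@H]1[C@@H]2C=C(C)[C@H](O[Si](C(C)C)(C(C)C)C(C)C)C[C@H]2[C@@](C)(O)C[C@@H]1O | intermediate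
17 | trimethylammonium iodide of 16 | C[N+](C)(C)CC(C(=O)OC(C)(C)C)[C@@H]1[C@@H]2C=C(C)[C@H](O[Si](C(C)C)(C(C)C)C(C)C)C[C@H]2[C@@](C)(O)C[C@@H]1O.[I-] | intermediate
18 | tert-butyl 2-(decalin-4-yl)acrylate with 1-OH, 3-OH, 7-silyloxy | C=C(C(=O)OC(C)(C)C)[C@@H]1[C@@H]2C=C(C)[C@H](O[Si](C(C)C)(C(C)C)C(C)C)C[C@H]2[C@@](C)(O)C[C@@H]1O | intermediate
19 | 2-butyne-1,4-diol | OCC#CCO | starting material
20 | (E)-2-(tributylstannyl)but-2-ene-1,4-diol (CH2OH groups cis) | OC/C=C(\CO)[Sn](CCCC)(CCCC)CCCC | intermediate
21 | 2,2-dimethyl-5-(tributylstannyl)-4,7-dihydro-1,3-dioxepine | CC1(C)OCC=C(CO1)[Sn](CCCC)(CCCC)CCCC | intermediate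
22 | (2,2-dimethyl-4,7-dihydro-1,3-dioxepin-5-yl)lithium | [Li]C1=CCOC(C)(C)OC1 | intermediate
23 | 2,2-dimethyl-4,7-dihydro-1,3-dioxepine-5-carboxylic acid | CC1(C)OCC=C(CO1)C(=O)O | intermediate
24 | mixed anhydride of 23 and 2,4,6-trichlorobenzoic acid | CC1(C)OCC=C(CO1)C(=O)OC(=O)c1c(Cl)cc(Cl)cc1Cl | intermediate
25 | 18 esterified at C3–O with the dioxepine carboxylic acid | C=C(C(=O)OC(C)(C)C)[C@@H]1[C@@H]2C=C(C)[C@H](O[Si](C(C)C)(C(C)C)C(C)C)C[C@H]2[C@@](C)(O)C[C@@H]1OC(=O)C1=CCOC(C)(C)OC1 | intermediate
26 | 25 with free C7–OH (cis to H-8a) | C=C(C(=O)OC(C)(C)C)[C@@H]1[C@@H]2C=C(C)[C@H](O)C[C@H]2[C@@](C)(O)C[C@@H]1OC(=O)C1=CCOC(C)(C)OC1 | intermediate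
27 | C7 acetate with inverted C7 (trans to H-8a); tert-butyl ester and acetonide still in place | C=C(C(=O)OC(C)(C)C)[C@@H]1[C@@H]2C=C(C)[C@@H](OC(C)=O)C[C@H]2[C@@](C)(O)C[C@@H]1OC(=O)C1=CCOC(C)(C)OC1 | intermediate
28 | CNP0468194.2: 2-[7-acetoxy-1-hydroxy-3-{[(E)-4-hydroxy-2-(hydroxymethyl)but-2-enoyl]oxy}-1,6-dimethyl-1,2,3,4,4a,7,8,8a-octahydronaphthalen-4-yl]acrylic acid, configuration as in the SMILES | C=C(C(=O)O)[C@@H]1[C@@H]2C=C(C)[C@@H](OC(C)=O)C[C@H]2[C@@](C)(O)C[C@@H]1OC(=O)/C(=C/CO)CO | target

Total step count: 18. Longest linear sequence: 15 steps (steps 1–11 and 15–18); steps 12–14 make the side-chain acid.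

Steps most likely to fail

Step 5. Ligand exchange of the titanacyclopropane onto a 1,1-disubstituted alkene is slow, so the Grignard reagent may instead reduce or alkylate the ester before cyclopropanation. The fallback sets out from 7 and replaces the titanium coupling by a carbenoid route. Lemieux–Johnson cleavage of the isopropenyl group (OsO4 cat., NaIO4, 2,6-lutidine, dioxane/H2O) should give the methyl ketone F1. Intramolecular McMurry keto ester coupling (TiCl3, LiAlH4, Et3N, DME, reflux, high dilution) should close the five-membered ring as the cyclic enol ether F2. Mild acid (oxalic acid, wet THF) should hydrolyse it to the hydrindan-2-one F3. TMSCl, Et3N, DMF, 80 °C should give the more substituted silyl enol ether F4, and Simmons–Smith cyclopropanation (Et2Zn, CH2I2, CH2Cl2, 0 °C) the silyloxycyclopropane F5. F5 is opened with FeCl3 in DMF and then NaOAc exactly as 8, which returns the route at 10.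

Step 6. The alkoxy radical may fragment at the external cyclopropane bond, or FeCl3 may chlorinate the C5=C6 alkene or strip the silyl ether, and elimination of HCl may give the non-conjugated alkene. The fallback sets out from 8 and traps the ring-enlarged radical with oxygen instead of chlorine: Mn(acac)3 (cat.), O2, toluene, rt should give the hydroperoxy ketone F6, reduced in the same flask with PPh3 to the hydroxy ketone F7. This tertiary aldol is reversible, so a wrong C1 epimer can equilibrate toward the axial alcohol. Treatment of F7 with LiN(iPr)2 (2.2 equiv) at −78 °C, which forms the α′-enolate of the lithium aldolate, and then 12 should give 14 directly, where the route resumes.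

Step 17. Activation of the hindered axial allylic alcohol may lead to elimination to a diene or to SN2′ attack instead of clean inversion. The fallback sets out from 26 and inverts C7 by oxidation and reduction: MnO2, CH2Cl2, rt should give the enone F8; NaBH4, CeCl3·7H2O, MeOH, −78 °C should deliver hydride axially, as in the reduction of carvone to cis-carveol, to give the equatorial alcohol F9; Ac2O, pyridine, DMAP then gives 27.

Further compounds
F1 | step 5 | methyl ketone: 7 with the isopropenyl group cleaved to acetyl | CCOC(=O)C[C@@H]1C=C(C)[C@H](O[Si](C(C)C)(C(C)C)C(C)C)C[C@H]1C(C)=O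
F2 | step 5 | cyclic enol ether: five-membered ring with C3(OEt)=C1(CH3), trans-fused to ring 2 | CC1=C(OCC)C[C@@H]2C=C(C)[C@H](O[Si](C(C)C)(C(C)C)C(C)C)C[C@@H]12
F3 | step 5 | hydrindan-2-one: C3 ketone flanked by C4H2 and C1H(CH3), C1 epimers | CC1C(=O)C[C@@H]2C=C(C)[C@H](O[Si](C(C)C)(C(C)C)C(C)C)C[C@@H]12
F4 | step 5 | trimethylsilyl enol ether C3(OSiMe3)=C1(CH3) of F3 | CC1=C(O[Si](C)(C)C)C[C@@H]2C=C(C)[C@H](O[Si](C(C)C)(C(C)C)C(C)C)C[C@@H]12
F5 | step 5 | trimethylsilyl ether of cyclopropanol 8 | C[Si](C)(C)O[C@]12C[C@@H]3C=C(C)[C@H](O[Si](C(C)C)(C(C)C)C(C)C)C[C@H]3[C@@]1(C)C2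
F6 | step 6 | hydroperoxy ketone: C3 ketone, C1 (CH3)(OOH), no C4 substituent | O=C1C[C@@H]2C=C(C)[C@H](O[Si](C(C)C)(C(C)C)C(C)C)C[C@H]2[C@@](C)(OO)C1
F7 | step 6 | hydroxy ketone: C3 ketone, C1 (CH3)(OH), no C4 substituent | O=C1C[C@@H]2C=C(C)[C@H](O[Si](C(C)C)(C(C)C)C(C)C)C[C@H]2[C@@](C)(O)C1
F8 | step 17 | C7 enone of 26 | C=C(C(=O)OC(C)(C)C)[C@@H]1[C@@H]2C=C(C)C(=O)C[C@H]2[C@@](C)(O)C[C@@H]1OC(=O)C1=CCOC(C)(C)OC1
F9 | step 17 | C7 epimer of 26 (hydroxyl trans to H-8a) | C=C(C(=O)OC(C)(C)C)[C@@H]1[C@@H]2C=C(C)[C@@H](O)C[C@H]2[C@@](C)(O)C[C@@H]1OC(=O)C1=CCOC(C)(C)OC1
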